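Locants follow the 7-oxabicyclo[4.1.0]hept-3-ene numbering of the target: C1 quaternary epoxide carbon, C2 ketone, C3 heptenyl-bearing carbon, C4 CH2OH-bearing carbon, C5 carbinol, C6 epoxide CH, O7.
Retrosynthesis: cut the side-chain C=C (cross-metathesis), then O7–C6 (oxirane from a trans 1-hydroxy-6-mesylate), then C1–C2 and C3=C4 together, which splits the carbocycle into two halves of similar size.
Enabling feature: C1(O)–C2(=O) is an α-ketol pair and C2(=O)–C3=C4 is an aldol enone. C2, C3 and the heptenyl chain are therefore 2-nonenal used as an acyl-anion/enol bis-nucleophile, and C4–C5–C6–C1 is the four-carbon chain of tartaric acid with two electrophilic ends.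
Forward: D-tartrate acetonide → bis(N-methoxy-N-methylamide) → allyl keto amide. A one-flask annulation with metalated 1-ethoxynonadiene and LiCH2OLi closes the six-membered ring. Acetonide shift and mesylation/closure then build the oxirane, and metathesis and acidolysis finish.
Stereochemistry: C5 and C6 come from (S,S)-tartrate and C1 from magnesium chelation to O6. C6 is inverted in the SN2 oxirane closure, so O7 ends syn to the C5 hydroxyl. Both (E)-alkenes are the thermodynamic isomers.

Key step: step 4

Remark: the enol-ether geometry drawn for 7 and 9 assumes retention at the metalated carbon. It is lost on hydrolysis and has no bearing on the product.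

Step 1
Reactants: 1 dimethyl (4S,5S)-2,2-dimethyl-1,3-dioxolane-4,5-dicarboxylate (acetonide of dimethyl D-tartrate)
Product: 2 (4S,5S)-N4,N5-dimethoxy-N4,N5,2,2-tetramethyl-1,3-dioxolane-4,5-dicarboxamide
Conditions: MeNH(OMe)·HCl, i-PrMgCl, THF, −20 to 0 °C
Reagents that add atoms: N,O-dimethylhydroxylamine hydrochloride, CNOC.Cl
Why: Aminolysis of both esters by the chloromagnesium amide of N,O-dimethylhydroxylamine (Weinreb amide formation) is fast at low temperature and should not touch the two acetonide-bearing stereocentres.

Step 2
Reactants: 2 bis(N-methoxy-N-methylamide)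
Product: 3 (4S,5S)-5-(but-3-enoyl)-N-methoxy-N,2,2-trimethyl-1,3-dioxolane-4-carboxamide
Conditions: allylMgBr (1 equiv), THF, −78 °C; pH 7 buffer
Reagents that add atoms: allylmagnesium bromide, C=CC[Mg]Br
Why: Weinreb ketone synthesis: the magnesium-chelated tetrahedral adduct cannot collapse before the quench, the two amides of C2-symmetric 2 are equivalent so either one gives 3, the anionic mono-adduct should react more slowly than 2, and a neutral quench keeps the β,γ-alkene and the stereocentre next to the ketone in place.

Step 3
Reactants: 4 (E)-non-2-enal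
Product: 5 (E)-1,1-diethoxynon-2-ene
Conditions: HC(OEt)3, EtOH, NH4NO3 (cat.), 23 °C
Reagents that add atoms: triethyl orthoformate, CCOC(OCC)OCC
Why: Acid-catalysed acetalisation with the orthoformate as ethoxy source and water scavenger is standard for enals and keeps the (E)-alkene.

Step 4
Reactants: 5 (E)-1,1-diethoxynon-2-ene; 3 allyl keto amide; 6 (tributylstannyl)methanol
Product: 11 (4R,5S,6R)-6-allyl-2-[(E)-hept-1-enyl]-6-hydroxy-3-(hydroxymethyl)-4,5-(isopropylidenedioxy)cyclohex-2-en-1-one (target locants 5R,6S,1R), via dienylmagnesium bromide 7 (not isolated), via lithium lithiomethoxide 8 (not isolated), via carbinol amide 9 (not isolated), via seco diketone 10 (not isolated)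
Conditions: 5, n-BuLi/t-BuOK (2.2 equiv), THF, −95 °C; MgBr2·OEt2, −78 °C; 3, −78 °C; 8 [from 6, n-BuLi (2 equiv), THF, −78 to 0 °C, added by cannula], −78 to −20 °C; AcOH, H2O, 23 °C; DBU, 23 °C
Reagents that add atoms: water, O
Why: Proposed new method: the superbase removes an allylic proton of 5 with 1,4-loss of ethoxide and then the C–H next to oxygen, so that after transmetalation 7 acts first as an acyl anion (closest known type: addition of α-metalated 1-alkoxy-1,3-dienes to ketones) and forms C1–C2 at the ketone of 3, while the less electrophilic N-methoxy-N-methylamide waits as the masked C4 carbonyl and is then turned by 8 into a stable chelated adduct (Weinreb ketone synthesis). The acidic quench frees the C4 hydroxy ketone and hydrolyses the dienol ether to the β,γ-unsaturated ketone 10, whose doubly activated C3–H2 is deprotonated by DBU and closes the carbocycle by a 6-(enolendo)-exo-trig aldol addition to C4=O, and E1cB loss of water gives C3=C4 (closest known type: the aldol-condensation half of a Robinson annulation). The only lasting new stereocentre, C1, is set by a Cram chelate of magnesium between the ketone oxygen and the dioxolane oxygen on C6, so that 7 enters from the side of C6–H, anti to the C5 branch, which places O1 trans to O6 as the later oxirane closure demands. Chemoselectivity (ketone before amide) rests on the electrophilicity gap and on chelate acceleration, and site selectivity in the ring closure rests on the acidity of C3–H2 and on α-attack giving a six-membered ring where γ-attack would give an eight-membered one. The trans-dioxolane disfavours five-membered lactol or lactone formation between O1 and C4 but allows the trans-fused six-membered ring, and dehydration to the cross-conjugated dienone makes the sequence irreversible. The (E)-geometry of the heptenyl group is the thermodynamic outcome of the elimination and of the dienolate equilibrium.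

Step 5
Reactants: 11 cyclohexenone with the 5,6-acetonide
Product: 12 isomeric acetonide in which O5 and the oxygen of the C4 CH2O group form a 2,2-dimethyl-1,3-dioxane while the C6 and C1 hydroxyls are free (1R,5R,6S)
Conditions: camphor-10-sulfonic acid (cat.), CH2Cl2, 23 °C
Reagents that add atoms: none
Why: Acid-catalysed acetonide migration under thermodynamic control: opening of the strained trans-fused dioxolane at O6 gives an oxocarbenium ion on O5 that the neighbouring primary alcohol captures, just as trans-diequatorial diols give way to 1,3-dioxanes in 4,6-O-isopropylidene hexopyranosides, and no stereocentre is touched.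

Step 6
Reactants: 12 1,3-dioxane diol
Product: 14 (1R,5R,6R)-1-allyl-7-oxabicyclo[4.1.0]hept-3-en-2-one carrying the (E)-heptenyl group at C3 and the O5/CH2O acetonide, via mesylate 13 (not isolated)
Conditions: MsCl, Et3N, CH2Cl2, 0 °C; then DBU, 0 to 23 °C
Reagents that add atoms: methanesulfonyl chloride, CS(=O)(=O)Cl (atoms kept only in 13)
Why: Sulfonylation picks the only secondary alcohol (the C1 hydroxyl is tertiary), and the C1 alkoxide then displaces the trans mesylate in a 3-exo-tet intramolecular Williamson reaction with inversion at C6, as in the making of 2,3-anhydro sugars from acetal-locked hydroxy sulfonates, which puts O7 on the face of O5.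

Step 7
Reactants: 14 allyl epoxide; 15 tert-butyl methacrylate
Product: 16 tert-butyl (E)-2-methylbut-2-enoate side chain on C1 of the acetonide-protected epoxy enone (1R,5R,6R)
Conditions: 15 (excess), second-generation Hoveyda–Grubbs catalyst (cat.), CH2Cl2, 40 °C
Reagents that add atoms: none
Why: Olefin cross-metathesis of a monosubstituted alkene with a methacrylate should engage the allyl group faster than the hindered internal diene and gives the trisubstituted (E)-enoate as the thermodynamic isomer.

Step 8
Reactants: 16 protected ester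
Product: 17 (E)-4-[(1R,5R,6R)-3-[(E)-hept-1-enyl]-5-hydroxy-4-(hydroxymethyl)-2-oxo-7-oxabicyclo[4.1.0]hept-3-en-1-yl]-2-methylbut-2-enoic acid (target)
Conditions: CF3CO2H, CH2Cl2, H2O, 0 to 23 °C
Reagents that add atoms: none
Why: Acidolysis removes the tert-butyl ester as isobutene and hydrolyses the 1,3-dioxane acetal, while the electron-poor α-keto epoxide should resist opening, so no stereocentre changes.

Compound list
1 | dimethyl (4S,5S)-2,2-dimethyl-1,3-dioxolane-4,5-dicarboxylate | COC(=O)[C@H]1OC(C)(C)O[C@@H]1C(=O)OC | starting material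
2 | (4S,5S)-N4,N5-dimethoxy-N4,N5,2,2-tetramethyl-1,3-dioxolane-4,5-dicarboxamide | CON(C)C(=O)[C@H]1OC(C)(C)O[C@@H]1C(=O)N(C)OC | intermediate
3 | (4S,5S)-5-(but-3-enoyl)-N-methoxy-N,2,2-trimethyl-1,3-dioxolane-4-carboxamide | C=CCC(=O)[C@H]1OC(C)(C)O[C@@H]1C(=O)N(C)OC | intermediate
4 | (E)-non-2-enal | CCCCCC/C=C/C=O | starting material
5 | (E)-1,1-diethoxynon-2-ene | CCCCCC/C=C/C(OCC)OCC | intermediate
6 | (tributylstannyl)methanol | CCCC[Sn](CCCC)(CCCC)CO | starting material
7 | [(1Z,3E)-1-ethoxynona-1,3-dien-1-yl]magnesium bromide | CCCCC/C=C/C=C(/OCC)[Mg]Br | intermediate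
8 | lithium lithiomethoxide (LiCH2OLi) | [Li]CO[Li] | intermediate
9 | (4S,5S)-5-[(4R,5E,7E)-5-ethoxy-4-hydroxytrideca-1,5,7-trien-4-yl]-N-methoxy-N,2,2-trimethyl-1,3-dioxolane-4-carboxamide | CCCCC/C=C/C=C(/OCC)[C@@](O)(CC=C)[C@H]1OC(C)(C)O[C@@H]1C(=O)N(C)OC | intermediate
10 | (4S,5S)-2,2-dimethyl-1,3-dioxolane bearing 2-hydroxyacetyl at C4 and (4R,7E)-4-hydroxy-5-oxotrideca-1,7-dien-4-yl at C5 | CCCCC/C=C/CC(=O)[C@@](O)(CC=C)[C@H]1OC(C)(C)O[C@@H]1C(=O)CO | intermediate
11 | (4R,5S,6R)-6-allyl-2-[(E)-hept-1-enyl]-6-hydroxy-3-(hydroxymethyl)-4,5-(isopropylidenedioxy)cyclohex-2-en-1-one | CCCCC/C=C/C1=C(CO)[C@H]2OC(C)(C)O[C@@H]2[C@](O)(CC=C)C1=O | intermediate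
12 | isomer of 11 with the acetonide on O5 and the CH2O oxygen (1,3-dioxane), C6–OH and C1–OH free, (1R,5R,6S) | CCCCC/C=C/C1=C2COC(C)(C)O[C@H]2[C@H](O)[C@](O)(CC=C)C1=O | intermediate
13 | 6-methanesulfonate of 12 | CCCCC/C=C/C1=C2COC(C)(C)O[C@H]2[C@H](OS(C)(=O)=O)[C@](O)(CC=C)C1=O | intermediate
14 | (1R,5R,6R)-1-allyl epoxy enone with the O5/CH2O acetonide | CCCCC/C=C/C1=C2COC(C)(C)O[C@H]2[C@H]3O[C@@]3(CC=C)C1=O | intermediate
15 | tert-butyl methacrylate | C=C(C)C(=O)OC(C)(C)C | starting material
16 | tert-butyl ester, O5/CH2O acetonide of the target | CCCCC/C=C/C1=C2COC(C)(C)O[C@H]2[C@H]3O[C@@]3(C/C=C(\C)C(=O)OC(C)(C)C)C1=O | intermediate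
17 | (E)-4-[(1R,5R,6R)-3-[(E)-hept-1-enyl]-5-hydroxy-4-(hydroxymethyl)-2-oxo-7-oxabicyclo[4.1.0]hept-3-en-1-yl]-2-methylbut-2-enoic acid | CCCCC/C=C/C1=C(CO)[C@@H](O)[C@H]2O[C@@]2(C/C=C(\C)C(=O)O)C1=O | target

Total step count: 8. Longest linear sequence: 7 (steps 1, 2, 4, 5, 6, 7, 8).

Steps most likely to fail

Step 4. The basic dienylmetal may enolise the allyl ketone. Chelation control may erode and give poor facial selectivity at C1. The aldol closure may also stay incomplete in the crowded one-flask medium. The fallback uses known chemistry, sets out from 3 and comes back at 10. 1,3-Dithiane is alkylated with (E)-1-bromooct-2-ene (n-BuLi, THF) to 2-[(E)-oct-2-en-1-yl]-1,3-dithiane F1. Its lithio derivative (n-BuLi, THF, −30 °C) is added to 3 precomplexed with MgBr2·OEt2 (Corey–Seebach umpolung under chelation control) and gives, after isolation, the dithiane carbinol amide F2. A separate Weinreb ketone synthesis with 8 gives the dithiane hydroxy ketone F3. MeI, CaCO3 and aqueous MeCN then unmask the ketone to 10, which is isolated and cyclised with DBU to 11.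

Step 7. The catalyst may attack the heptenyl diene competitively, and turnover with the 1,1-disubstituted partner may be slow. The fallback sets out from 14 and comes back at 16. Dihydroxylation of the more accessible monosubstituted alkene (OsO4 cat., N-methylmorpholine N-oxide) gives the side-chain diol F4. NaIO4 cleavage gives the aldehyde F5. A Wittig reaction with tert-butyl 2-(triphenylphosphoranylidene)propanoate in CH2Cl2 at 23 °C installs the (E)-enoate of 16.

Step 5. The acetal migration may be incomplete or unselective, stopping at a mixture or moving the acetal onto O6 and O1. The fallback sets out from 11 and comes back at 12. Aqueous AcOH hydrolyses the strained dioxolane to the tetraol F6. Kinetic acetalisation with 2-methoxypropene and pyridinium p-toluenesulfonate at −20 °C, which starts at the primary alcohol, then closes the 1,3-dioxane of 12.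

Further compounds
F1 | step 4 | 2-[(E)-oct-2-en-1-yl]-1,3-dithiane | CCCCC/C=C/CC1SCCCS1
F2 | step 4 | dithiane carbinol amide (analogue of 9 with a 1,3-dithiane at C2) | CCCCC/C=C/CC1(SCCCS1)[C@@](O)(CC=C)[C@H]2OC(C)(C)O[C@@H]2C(=O)N(C)OC
F3 | step 4 | dithiane hydroxy ketone (analogue of 10 with a 1,3-dithiane at C2) | CCCCC/C=C/CC1(SCCCS1)[C@@](O)(CC=C)[C@H]2OC(C)(C)O[C@@H]2C(=O)CO
F4 | step 7 | side-chain diol from 14 (2,3-dihydroxypropyl on C1, mixture at the new carbinol) | CCCCC/C=C/C1=C2COC(C)(C)O[C@H]2[C@H]3O[C@@]3(CC(O)CO)C1=O
F5 | step 7 | aldehyde from 14 (2-oxoethyl on C1) | CCCCC/C=C/C1=C2COC(C)(C)O[C@H]2[C@H]3O[C@@]3(CC=O)C1=O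
F6 | step 5 | tetraol (4R,5S,6R)-6-allyl-2-[(E)-hept-1-enyl]-4,5,6-trihydroxy-3-(hydroxymethyl)cyclohex-2-en-1-one | CCCCC/C=C/C1=C(CO)[C@@H](O)[C@H](O)[C@](O)(CC=C)C1=O
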